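**Retrosynthetic overview**

1. The strategy rests on the only stereocentre, C2 of the dihydropyranone ring C: a benzylic carbon β to the C4 ketone that carries the chromene ring B through the single C2–C1' bond, so ring C can be carried as a flat chromone and C2 created when the aryl group is delivered.
2. Last disconnections: the phenol O–MOM bond, then C2–C1' by catalytic enantioselective 1,4-addition of (2,2-dimethylchromen-6-yl)boronic acid to 7-(methoxymethoxy)-6,8-diprenylchromone.
3. Chromone (rings A and C): 2,4-dihydroxyacetophenone → 3,5-diiodide → 4-O-MOM ether → twofold linear Suzuki–Miyaura prenylation → amide-acetal annulation.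
4. Boronic acid (ring B with its pyran ring): 4-bromophenol → 1,1-dimethylpropargyl ether → thermal Claisen/electrocyclisation cascade → bromine–lithium–boron exchange.
5. Ring order: the chromene pyran ring and the pyranone ring C are closed on separate fragments, the two bicycles are then joined, and no ring is formed afterwards.

Key step: step 9

Remark: C2 is read as S from the SMILES (O1 > C1' > C3 > H). The (R) antipode of t-BuPyOx is assigned to this sense by analogy with unsubstituted chromone. This is to be checked on the first run by comparing the circular dichroism of the product with that of a known (2S)-flavanone, and the ligand antipode exchanged if the sense is reversed.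

Ligands: t-BuXPhos is 2-(di-tert-butylphosphino)-2',4',6'-triisopropylbiphenyl; (R)-t-BuPyOx is (R)-4-tert-butyl-2-(pyridin-2-yl)-4,5-dihydrooxazole.

**Route**

Step 1
Reactants: 1 2,4-dihydroxyacetophenone
Product: 3 2,4-dihydroxy-3,5-diiodoacetophenone, via 2,4-dihydroxy-3-iodoacetophenone 2 (not isolated)
Conditions: I2 (0.85 equiv), HIO3 (0.45 equiv), EtOH/H2O, 35 °C
Reagents that add atoms: iodine (II); iodic acid (OI(=O)=O)
Why: Electrophilic aromatic iodination in which HIO3 reoxidises the iodide formed, so that all iodine is used; C3 and C5 are each ortho/para to both hydroxyl groups and are the only activated positions, C3 expected to react first (compound 2) and C5 second.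

Step 2
Reactants: 3 2,4-dihydroxy-3,5-diiodoacetophenone
Product: 4 2-hydroxy-3,5-diiodo-4-(methoxymethoxy)acetophenone
Conditions: MOMCl (1.1 equiv), K2CO3, acetone, 0 °C → rt
Reagents that add atoms: chloromethyl methyl ether (COCCl)
Why: Williamson-type O-alkylation of the more acidic, non-chelated 4-OH (flanked by two iodines and para to the acetyl group), while the 2-OH stays locked in its hydrogen bond to the ketone and is not alkylated by one equivalent of the chloride.

Step 3
Reactants: 4 2-hydroxy-3,5-diiodo-4-(methoxymethoxy)acetophenone; 5 prenylboronic acid pinacol ester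
Product: 7 2-hydroxy-4-(methoxymethoxy)-3,5-bis(3-methylbut-2-en-1-yl)acetophenone, via 3-iodo-5-prenyl intermediate 6 (not isolated)
Conditions: 5 (3.5 equiv), Pd(OAc)2 (5 mol%), t-BuXPhos (10 mol%), K3PO4 (aq.), THF, 40 °C
Reagents that add atoms: none
Why: Twofold Suzuki–Miyaura allyl–aryl coupling in which SE2' transmetalation gives a tertiary σ-allylpalladium that, held back from reductive elimination by the bulky di-tert-butylbiarylphosphine, equilibrates through the π-allyl to the primary σ-prenyl complex and then eliminates to the linear prenylarene; the less hindered C5 iodide should react first (compound 6) and the excess boronate drives the coupling at C3.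

Step 4
Reactants: 7 2-hydroxy-4-(methoxymethoxy)-3,5-bis(3-methylbut-2-en-1-yl)acetophenone
Product: 8 (E)-3-(dimethylamino)-1-[2-hydroxy-4-(methoxymethoxy)-3,5-bis(3-methylbut-2-en-1-yl)phenyl]prop-2-en-1-one
Conditions: Me2NCH(OMe)2 (3 equiv), toluene, 90 °C
Reagents that add atoms: N,N-dimethylformamide dimethyl acetal (COC(OC)N(C)C)
Why: Condensation of the methyl ketone with the amide acetal (enaminone formation) supplies the future C2 carbon of ring C, the chelated phenol being a poor partner for O-methylation by the acetal at this temperature.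

Step 5
Reactants: 8 (E)-3-(dimethylamino)-1-[2-hydroxy-4-(methoxymethoxy)-3,5-bis(3-methylbut-2-en-1-yl)phenyl]prop-2-en-1-one
Product: 10 7-(methoxymethoxy)-6,8-bis(3-methylbut-2-en-1-yl)-4H-chromen-4-one, via 2-(dimethylamino)chromanone 9 (not isolated)
Conditions: AcOH/toluene (1:10), 60 °C
Reagents that add atoms: none
Why: Acid-promoted 6-endo oxa-Michael addition of the phenol to the protonated enaminone gives aminal 9 and β-elimination of dimethylamine aromatises the pyranone (chromone annulation), acetic acid being too weak to cleave the aryl MOM ether or to protonate the prenyl alkenes.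

Step 6
Reactants: 11 4-bromophenol; 12 3-chloro-3-methylbut-1-yne
Product: 13 1-bromo-4-[(2-methylbut-3-yn-2-yl)oxy]benzene
Conditions: K2CO3, KI (cat.), CuI (cat.), acetone, 55 °C
Reagents that add atoms: none
Why: Copper-assisted O-alkylation of the phenoxide by the tertiary propargylic chloride, in which ionisation through the copper acetylide makes substitution at the quaternary carbon possible, the standard entry to aryl 1,1-dimethylpropargyl ethers.

Step 7
Reactants: 13 1-bromo-4-[(2-methylbut-3-yn-2-yl)oxy]benzene
Product: 16 6-bromo-2,2-dimethyl-2H-chromene, via allenylphenol 14 (not isolated), via ortho-quinone methide 15 (not isolated)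
Conditions: PhNEt2, 190 °C
Reagents that add atoms: none
Why: Aryl propargyl ether Claisen rearrangement ([3,3]) followed by enolisation gives allenylphenol 14, a 1,5-hydrogen shift gives quinone methide 15, and oxa-6π electrocyclisation closes the pyran ring, the two ortho positions being equivalent because bromine sits para to oxygen.

Step 8
Reactants: 16 6-bromo-2,2-dimethyl-2H-chromene
Product: 19 (2,2-dimethyl-2H-chromen-6-yl)boronic acid, via aryllithium 17 (not isolated), via lithium triisopropoxyborate 18 (not isolated)
Conditions: n-BuLi, THF, −78 °C; B(Oi-Pr)3, −78 °C → rt; 1 M HCl, 0 °C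
Reagents that add atoms: triisopropyl borate (CC(C)OB(OC(C)C)OC(C)C); water (O)
Why: Bromine–lithium exchange at −78 °C outruns any reaction at the chromene alkene, the aryllithium is captured by the borate as ate complex 18, and cold dilute acid hydrolyses the isopropyl esters to the boronic acid.

Step 9
Reactants: 10 7-(methoxymethoxy)-6,8-bis(3-methylbut-2-en-1-yl)-4H-chromen-4-one; 19 (2,2-dimethyl-2H-chromen-6-yl)boronic acid
Product: 20 (2S)-2-(2,2-dimethyl-2H-chromen-6-yl)-7-(methoxymethoxy)-6,8-bis(3-methylbut-2-en-1-yl)chroman-4-one
Conditions: 19 (2.5 equiv), Pd(OCOCF3)2 (10 mol%), (R)-t-BuPyOx (12 mol%), NH4PF6 (30 mol%), H2O (5 equiv), ClCH2CH2Cl, 50 °C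
Reagents that add atoms: none
Why: The boronic acid transmetalates to the cationic, t-BuPyOx-ligated divalent palladium, the aryl–palladium binds the chromone C2=C3 bond and inserts so that C1' bonds to C2 (the enantiodetermining migratory insertion), and the C3-bound palladium enolate is protonated by water, releasing the flavanone and the divalent catalyst without a change of oxidation state. The closest known reaction type is the enantioselective conjugate addition of arylboronic acids to chromones under divalent-palladium/pyridine-oxazoline catalysis, with the Hayashi–Miyaura 1,4-addition under monovalent-rhodium catalysis as its relative. No ring is closed, since ring C is already in place as the pyranone; only the C2–C1' bond forms and the reversible chalcone/phenoxide manifold of a ring-closing flavanone synthesis is never entered. The new stereocentre C2 is controlled by the ligand alone, the tert-butyl group of the oxazoline blocking one quadrant so that the aryl group reaches one face of the flat, achiral chromone, the (R) ligand being expected to give 2S. The step needs face selectivity, 1,4- over 1,2-addition and preference for the chromone alkene over the chromene and prenyl alkenes: the vinylogous-ester polarisation and the free C2–H direct the aryl group to C2, the trisubstituted prenyl alkenes are remote and insert poorly, and the electron-rich cis-disubstituted chromene alkene is a poorer acceptor for the electrophilic aryl–palladium than the enone. The absence of base and a neutral work-up protect the product from retro-oxa-Michael racemisation.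

Step 10
Reactants: 20 (2S)-2-(2,2-dimethyl-2H-chromen-6-yl)-7-(methoxymethoxy)-6,8-bis(3-methylbut-2-en-1-yl)chroman-4-one
Product: 21 (2S)-2-(2,2-dimethyl-2H-chromen-6-yl)-7-hydroxy-6,8-bis(3-methylbut-2-en-1-yl)chroman-4-one (the target)
Conditions: 3 M HCl (aq.)/MeOH (1:10), rt, stopped at full conversion; pH 7 buffer
Reagents that add atoms: none
Why: Acid-catalysed methanolysis of the MOM acetal (through the methoxymethyl oxocarbenium ion) should be faster in dilute acid at room temperature than protonation of the trisubstituted prenyl alkenes or the chromene alkene, and C2 is not at risk because opening of ring C requires base.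

**Compound list**

1 | 2,4-dihydroxyacetophenone | CC(=O)c1ccc(O)cc1O | starting material
2 | 2,4-dihydroxy-3-iodoacetophenone | CC(=O)c1ccc(O)c(I)c1O | intermediate
3 | 2,4-dihydroxy-3,5-diiodoacetophenone | CC(=O)c1cc(I)c(O)c(I)c1O | intermediate
4 | 2-hydroxy-3,5-diiodo-4-(methoxymethoxy)acetophenone | CC(=O)c1cc(I)c(OCOC)c(I)c1O | intermediate
5 | prenylboronic acid pinacol ester, 4,4,5,5-tetramethyl-2-(3-methylbut-2-en-1-yl)-1,3,2-dioxaborolane | CC(C)=CCB1OC(C)(C)C(C)(C)O1 | starting material
6 | 2-hydroxy-3-iodo-4-(methoxymethoxy)-5-(3-methylbut-2-en-1-yl)acetophenone | CC(=O)c1cc(CC=C(C)C)c(OCOC)c(I)c1O | intermediate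
7 | 2-hydroxy-4-(methoxymethoxy)-3,5-bis(3-methylbut-2-en-1-yl)acetophenone | CC(=O)c1cc(CC=C(C)C)c(OCOC)c(CC=C(C)C)c1O | intermediate
8 | (E)-3-(dimethylamino)-1-[2-hydroxy-4-(methoxymethoxy)-3,5-bis(3-methylbut-2-en-1-yl)phenyl]prop-2-en-1-one | CN(C)/C=C/C(=O)c1cc(CC=C(C)C)c(OCOC)c(CC=C(C)C)c1O | intermediate
9 | 2-(dimethylamino)-7-(methoxymethoxy)-6,8-bis(3-methylbut-2-en-1-yl)chroman-4-one | CN(C)C1CC(=O)c2cc(CC=C(C)C)c(OCOC)c(CC=C(C)C)c2O1 | intermediate
10 | 7-(methoxymethoxy)-6,8-bis(3-methylbut-2-en-1-yl)-4H-chromen-4-one | O=c1ccoc2c1cc(CC=C(C)C)c(OCOC)c2CC=C(C)C | intermediate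
11 | 4-bromophenol | Oc1ccc(Br)cc1 | starting material
12 | 3-chloro-3-methylbut-1-yne | C#CC(C)(C)Cl | starting material
13 | 1-bromo-4-[(2-methylbut-3-yn-2-yl)oxy]benzene | C#CC(C)(C)Oc1ccc(Br)cc1 | intermediate
14 | 4-bromo-2-(3-methylbuta-1,2-dien-1-yl)phenol | CC(C)=C=Cc1cc(Br)ccc1O | intermediate
15 | 4-bromo-6-(3-methylbut-2-en-1-ylidene)cyclohexa-2,4-dien-1-one | CC(C)=CC=C1C=C(Br)C=CC1=O | intermediate
16 | 6-bromo-2,2-dimethyl-2H-chromene | CC1(C)C=Cc2cc(Br)ccc2O1 | intermediate
17 | (2,2-dimethyl-2H-chromen-6-yl)lithium | [Li]c1ccc2c(c1)C=CC(C)(C)O2 | intermediate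
18 | lithium (2,2-dimethyl-2H-chromen-6-yl)triisopropoxyborate | [Li+].CC(C)O[B-](OC(C)C)(OC(C)C)c1ccc2c(c1)C=CC(C)(C)O2 | intermediate
19 | (2,2-dimethyl-2H-chromen-6-yl)boronic acid | CC1(C)C=Cc2cc(B(O)O)ccc2O1 | intermediate
20 | (2S)-2-(2,2-dimethyl-2H-chromen-6-yl)-7-(methoxymethoxy)-6,8-bis(3-methylbut-2-en-1-yl)chroman-4-one | CC(C)=CCc1cc2c(c(CC=C(C)C)c1OCOC)O[C@H](c1ccc3c(c1)C=CC(C)(C)O3)CC2=O | intermediate
21 | (2S)-2-(2,2-dimethyl-2H-chromen-6-yl)-7-hydroxy-6,8-bis(3-methylbut-2-en-1-yl)chroman-4-one (the target natural product) | CC(C)=CCc1cc2c(c(CC=C(C)C)c1O)O[C@H](c1ccc3c(c1)C=CC(C)(C)O3)CC2=O | target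

**Step count**

Total steps: 10 (steps 1–5 for the chromone, steps 6–8 for the boronic acid, steps 9 and 10 after convergence).
Longest linear sequence: 7 steps (steps 1, 2, 3, 4, 5, 9 and 10, from compound 1).

**Steps most likely to fail**

Step 9 (key step). The electron-rich boronic acid may protodeboronate before it transmetalates. The aryl–palladium may insert Heck-fashion into the chromene alkene of a second boronic acid molecule. Facial selectivity may be poor on the electron-rich, 8-substituted chromone. The fallback closes ring C by oxa-Michael addition instead of joining the fragments by aryl addition, and obtains the enantiomer by resolution. It sets out from 7 and 16 and comes back at 20. Aryllithium 17, made from 16 as in step 8, is quenched with DMF to give 2,2-dimethyl-2H-chromene-6-carbaldehyde F1. Claisen–Schmidt condensation of 7 with this aldehyde (KOH, EtOH/H2O, rt) should give the 2'-hydroxychalcone F2. NaOAc in refluxing EtOH closes ring C by 6-endo oxa-Michael addition to the racemic MOM flavanone F3. Preparative HPLC on a chiral stationary phase then delivers 20, and the unwanted (2R)-enantiomer F4 is recycled through the same NaOAc equilibration.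

Step 3. Coupling may occur at the γ-carbon of the boronate (reverse-prenyl product), the iodide may be lost by protodeiodination, or the reaction may stall after the first coupling at the doubly ortho-substituted C3 iodide. The fallback abandons cross-coupling for direct C-alkylation of the phenoxide. It sets out from 1 and comes back at 7. Treatment of 1 with prenyl bromide in 10% aqueous KOH (0 °C → rt) should give, besides mono-C-prenylated and O-prenylated material, 2,4-dihydroxy-3,5-diprenylacetophenone F5, which is separated by chromatography. The sequence is short and known, at the cost of material throughput. Selective MOM protection of its non-chelated 4-OH (MOMCl, K2CO3, acetone) then gives 7.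

Step 10. Before the hindered MOM ether between two prenyl groups is fully cleaved, the liberated 7-OH may cyclise onto a neighbouring prenyl group under acid, or methanol or HCl may add across the chromene double bond. The fallback moves the acidic unmasking to a stage without chromene or stereocentre and finishes with fluoride instead of acid. It sets out from 10 (with 19) and comes back at 21. Chromone 10 is treated with dilute HCl in MeOH at rt to give 7-hydroxy-6,8-diprenylchromone F6, where over-exposure costs only early material and any chroman by-product is removed by chromatography. Silylation (TBSCl, imidazole, DMF) gives 7-(tert-butyldimethylsilyloxy)-6,8-diprenylchromone F7. The conjugate addition of 19 under the conditions of step 9 should give the (2S)-7-O-TBS flavanone F8. Buffered fluoride (n-Bu4NF/AcOH 1:1, THF, 0 °C) then frees the phenol to give 21 without strong acid or free base.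

**Further compounds**

F1 | step 9 | 2,2-dimethyl-2H-chromene-6-carbaldehyde | CC1(C)C=Cc2cc(C=O)ccc2O1
F2 | step 9 | (E)-3-(2,2-dimethyl-2H-chromen-6-yl)-1-[2-hydroxy-4-(methoxymethoxy)-3,5-bis(3-methylbut-2-en-1-yl)phenyl]prop-2-en-1-one | COCOc1c(CC=C(C)C)cc(C(=O)/C=C/c2ccc3c(c2)C=CC(C)(C)O3)c(O)c1CC=C(C)C
F3 | step 9 | racemic 2-(2,2-dimethyl-2H-chromen-6-yl)-7-(methoxymethoxy)-6,8-bis(3-methylbut-2-en-1-yl)chroman-4-one | CC(C)=CCc1cc2c(c(CC=C(C)C)c1OCOC)OC(c1ccc3c(c1)C=CC(C)(C)O3)CC2=O
F4 | step 9 | (2R)-2-(2,2-dimethyl-2H-chromen-6-yl)-7-(methoxymethoxy)-6,8-bis(3-methylbut-2-en-1-yl)chroman-4-one | CC(C)=CCc1cc2c(c(CC=C(C)C)c1OCOC)O[C@@H](c1ccc3c(c1)C=CC(C)(C)O3)CC2=O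
F5 | step 3 | 2,4-dihydroxy-3,5-bis(3-methylbut-2-en-1-yl)acetophenone | CC(=O)c1cc(CC=C(C)C)c(O)c(CC=C(C)C)c1O
F6 | step 10 | 7-hydroxy-6,8-bis(3-methylbut-2-en-1-yl)-4H-chromen-4-one | O=c1ccoc2c1cc(CC=C(C)C)c(O)c2CC=C(C)C
F7 | step 10 | 7-[(tert-butyldimethylsilyl)oxy]-6,8-bis(3-methylbut-2-en-1-yl)-4H-chromen-4-one | O=c1ccoc2c1cc(CC=C(C)C)c(O[Si](C)(C)C(C)(C)C)c2CC=C(C)C
F8 | step 10 | (2S)-7-[(tert-butyldimethylsilyl)oxy]-2-(2,2-dimethyl-2H-chromen-6-yl)-6,8-bis(3-methylbut-2-en-1-yl)chroman-4-one | CC(C)=CCc1cc2c(c(CC=C(C)C)c1O[Si](C)(C)C(C)(C)C)O[C@H](c1ccc3c(c1)C=CC(C)(C)O3)CC2=O
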